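**Plan**
1. Retrosynthetic cuts: first the two MOM ethers, then the biaryl bond C3–C1' (Suzuki–Miyaura). In the ring-B piece, both bonds that tie the pyran ring to the arene are then cut, C4–C4a (at C2') and O1–C8a (at C3'). This leads back to an aryne and 3-methylbut-2-enal.
2. Enabling feature: the 2,2-dimethyl-2H-pyran ring sits on two vicinal ring-B carbons, C2' bound to its sp2 CH (C4) and C3' bound to O1. A 2H-pyran is the valence isomer of a 1-oxatriene, here the o-quinone methide O=C3'–C2'=CH–CH=CMe2. That species is the ring-opened form of the benzoxete made from C2'≡C3' and the C=O of the enal.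
3. Helpers: SiMe3 on C3' and OTf on C2' trigger the aryne, and both are lost in the event. A second OTf on C1' polarises the aryne so that oxygen goes to C3', and it then serves as the coupling handle. MOM groups mask 4'-OH and 7-OH.
4. Forward order: ring B is dressed from 2-bromoisovanillin (steps 1–5), the pyran ring is annulated (step 6), and OTf is exchanged for Bpin (step 7). Rings A/C are closed separately from 2,4-dihydroxyacetophenone (steps 8–10). The halves are joined (step 11) and unmasked (step 12).
5. Stereochemistry: the target has no stereocentre. Its only stereo-element, the cis C3=C4 alkene of the pyran ring, is fixed by the ring.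

Key step: step 6

Remark on the chemistry: the target is achiral, so its constitution alone meets the request for a single enantiomer. Primed locants denote ring B: C1' is bonded to chromone C3, C2' = chromene C4a, C3' = chromene C8a, C4' carries OH, C5' carries OMe, C6' carries H.

**Step 1**
Reactants: 1 2-bromo-3-hydroxy-4-methoxybenzaldehyde
Product: 2 2-bromo-4-methoxy-3-(methoxymethoxy)benzaldehyde
Conditions: MOMCl, K2CO3, acetone, 0 °C → rt
Reagents that add atoms: chloromethyl methyl ether (MOMCl), COCCl
Why: Williamson-type O-alkylation of the only phenol gives the MOM acetal, a small group that withstands peracid, IBX, n-BuLi, fluoride and Pd/base and leaves with acid at the end.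

**Step 2**
Reactants: 2 2-bromo-4-methoxy-3-(methoxymethoxy)benzaldehyde
Product: 4 2-bromo-4-methoxy-3-(methoxymethoxy)phenol, via 2-bromo-4-methoxy-3-(methoxymethoxy)phenyl formate 3 (not isolated)
Conditions: mCPBA, CH2Cl2, rt; then K2CO3 (cat.), MeOH, rt
Reagents that add atoms: 3-chloroperbenzoic acid (mCPBA), O=C(OO)c1cccc(Cl)c1
Why: Baeyer–Villiger (Dakin-type) oxidation, in which the electron-rich para-methoxy aryl group migrates in the Criegee adduct and mild transesterification of formate 3 frees the phenol without touching Br or MOM.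

**Step 3**
Reactants: 4 2-bromo-4-methoxy-3-(methoxymethoxy)phenol
Product: 6 3-bromo-5-methoxy-4-(methoxymethoxy)benzene-1,2-diol, via 3-bromo-5-methoxy-4-(methoxymethoxy)cyclohexa-3,5-diene-1,2-dione 5 (not isolated)
Conditions: IBX, DMF, rt; then aq Na2S2O4, rt
Reagents that add atoms: 2-iodoxybenzoic acid (IBX), O=C1OI(=O)(O)c2ccccc12
Why: IBX ortho-oxygenation of an electron-rich phenol, in which the aryloxy-iodane delivers oxygen intramolecularly to the only free ortho carbon (the other carries Br) and o-quinone 5 is reduced at once by dithionite.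

**Step 4**
Reactants: 6 3-bromo-5-methoxy-4-(methoxymethoxy)benzene-1,2-diol
Product: 8 5-methoxy-4-(methoxymethoxy)-3-(trimethylsilyl)benzene-1,2-diol, via 3-bromo-5-methoxy-4-(methoxymethoxy)-1,2-bis(trimethylsilyloxy)benzene 7 (not isolated)
Conditions: HMDS, THF, 65 °C, evaporate; n-BuLi, THF, −78 °C; aq NH4Cl–MeOH, rt (under argon)
Reagents that add atoms: hexamethyldisilazane (HMDS), C[Si](C)(C)N[Si](C)(C)C
Why: O-silylation, fast Br/Li exchange and 1,3 O→C silyl migration (retro-Brook rearrangement) from the adjacent silyl ether place SiMe3 exactly where Br stood, and the remaining aryl silyl ether is hydrolysed in the mildly protic work-up.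

**Step 5**
Reactants: 8 5-methoxy-4-(methoxymethoxy)-3-(trimethylsilyl)benzene-1,2-diol
Product: 9 5-methoxy-4-(methoxymethoxy)-3-(trimethylsilyl)benzene-1,2-diyl bis(trifluoromethanesulfonate)
Conditions: Tf2O, pyridine, CH2Cl2, −20 → 0 °C
Reagents that add atoms: trifluoromethanesulfonic anhydride, O=S(=O)(OS(=O)(=O)C(F)(F)F)C(F)(F)F
Why: O-sulfonylation of both phenols, after which the triflate next to SiMe3 is the aryne leaving group and the outer one is the directing group and later coupling handle.

**Step 6**
Reactants: 9 5-methoxy-4-(methoxymethoxy)-3-(trimethylsilyl)benzene-1,2-diyl bis(trifluoromethanesulfonate); 10 3-methylbut-2-enal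
Product: 14 7-methoxy-8-(methoxymethoxy)-2,2-dimethyl-2H-chromen-5-yl trifluoromethanesulfonate, via 5-methoxy-4-(methoxymethoxy)-2,3-didehydrophenyl trifluoromethanesulfonate (aryne) 11 (not isolated), via 5-methoxy-6-(methoxymethoxy)-2-(2-methylprop-1-enyl)-2H-1-benzoxet-3-yl trifluoromethanesulfonate 12 (not isolated), via (6Z)-3-methoxy-2-(methoxymethoxy)-6-(3-methylbut-2-enylidene)-5-(triflyloxy)cyclohexa-2,4-dien-1-one (o-quinone methide) 13 (not isolated)
Conditions: CsF, excess 10, MeCN, rt → 45 °C, slow addition of 9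
Reagents that add atoms: none
Why: Fluoride removes the C3' silyl group and the adjacent C2' triflate departs (1,2-elimination of an o-silylaryl triflate; the C1' triflate has no silyl neighbour and stays), giving aryne 11, whose strained C2'≡C3' bond takes up the C=O group of 10 in an asynchronous [2+2] cycloaddition that starts with attack of the carbonyl oxygen and makes the aryl–O and aryl–C bonds of benzoxete 12 together. The four-membered ring opens at once by 4π electrocyclic cleavage of its sp3 C–O bond to o-quinone methide 13, and the 1-oxatriene O=C3'–C2'=CH–CH=CMe2 closes by a disrotatory oxa-6π electrocyclisation (O onto CMe2), which builds the six-membered 2H-pyran ring and restores the aromaticity of ring B. The closest known reaction type is the annulation of arynes with α,β-unsaturated aldehydes to 2H-chromenes, a relative of the insertion of arynes into the C=O bond of formamides. No stereocentre survives (the sp3 carbon of 12 is transient and racemic) and the new ring alkene can only be cis. The step needs oxygen on C3' and carbon on C2': the C1' triflyloxy group, the strongest σ-acceptor on the ring, distorts the aryne so that C3' is the electrophilic end and the charge building up at C2' lies next to it, as in the meta-selective additions to 3-(triflyloxy)arynes, and this must outweigh the weaker opposite pull of the small 4'-OMOM group. Chemoselectivity rests on the β,β-dimethyl group of 10, which blocks the competing [4+2] mode through the enal terminus, and on slow addition of 9 to excess 10, which keeps the aryne too dilute to intercept 13 before it cyclises.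

**Step 7**
Reactants: 14 7-methoxy-8-(methoxymethoxy)-2,2-dimethyl-2H-chromen-5-yl trifluoromethanesulfonate
Product: 15 2-[7-methoxy-8-(methoxymethoxy)-2,2-dimethyl-2H-chromen-5-yl]-4,4,5,5-tetramethyl-1,3,2-dioxaborolane
Conditions: B2pin2, PdCl2(dppf) (cat.), KOAc, 1,4-dioxane, 85 °C
Reagents that add atoms: bis(pinacolato)diboron, CC1(C)OB(OC1(C)C)B1OC(C)(C)C(C)(C)O1
Why: Miyaura borylation of an aryl triflate consumes the directing triflate under conditions to which the chromene alkene and the MOM ether are inert.

**Step 8**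
Reactants: 16 1-(2,4-dihydroxyphenyl)ethanone
Product: 17 1-[2-hydroxy-4-(methoxymethoxy)phenyl]ethanone
Conditions: MOMCl, K2CO3, acetone, rt
Reagents that add atoms: chloromethyl methyl ether (MOMCl), COCCl
Why: Chemoselective Williamson-type alkylation, because the 2-OH is held in a hydrogen bond to the ketone and only the 4-OH reacts.

**Step 9**
Reactants: 17 1-[2-hydroxy-4-(methoxymethoxy)phenyl]ethanone
Product: 18 (E)-3-(dimethylamino)-1-[2-hydroxy-4-(methoxymethoxy)phenyl]prop-2-en-1-one
Conditions: DMF-DMA, toluene, 90 °C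
Reagents that add atoms: N,N-dimethylformamide dimethyl acetal, COC(OC)N(C)C
Why: Condensation of the methyl ketone with the amide acetal gives the push–pull enaminone in its thermodynamic E geometry and supplies C2 of the chromone.

**Step 10**
Reactants: 18 (E)-3-(dimethylamino)-1-[2-hydroxy-4-(methoxymethoxy)phenyl]prop-2-en-1-one
Product: 19 3-iodo-7-(methoxymethoxy)-4H-chromen-4-one
Conditions: I2, CHCl3, rt
Reagents that add atoms: iodine, II
Why: Iodocyclisation of an o-hydroxyaryl enaminone, in which α-iodination is followed by addition–elimination of the phenol OH with loss of dimethylamine to close ring C as the 3-iodochromone.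

**Step 11**
Reactants: 15 2-[7-methoxy-8-(methoxymethoxy)-2,2-dimethyl-2H-chromen-5-yl]-4,4,5,5-tetramethyl-1,3,2-dioxaborolane; 19 3-iodo-7-(methoxymethoxy)-4H-chromen-4-one
Product: 20 3-[7-methoxy-8-(methoxymethoxy)-2,2-dimethyl-2H-chromen-5-yl]-7-(methoxymethoxy)-4H-chromen-4-one
Conditions: PdCl2(dppf) (cat.), Na2CO3, DME–H2O, 70 °C
Reagents that add atoms: none
Why: Suzuki–Miyaura coupling of a 3-iodochromone with an arylboronate is the standard isoflavone construction, and the reactive C–I bond allows a mild carbonate base that should not open the pyranone.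

**Step 12**
Reactants: 20 3-[7-methoxy-8-(methoxymethoxy)-2,2-dimethyl-2H-chromen-5-yl]-7-(methoxymethoxy)-4H-chromen-4-one
Product: 21 7-hydroxy-3-(8-hydroxy-7-methoxy-2,2-dimethyl-2H-chromen-5-yl)-4H-chromen-4-one
Conditions: HCl (cat.), MeOH–THF, 45 °C
Reagents that add atoms: none
Why: Acid-catalysed transacetalisation removes both MOM groups in one operation under conditions mild enough for the 2,2-dimethylchromene alkene and the chromone.

**Compound list**
1 | 2-bromo-3-hydroxy-4-methoxybenzaldehyde | COc1ccc(C=O)c(Br)c1O | starting material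
2 | 2-bromo-4-methoxy-3-(methoxymethoxy)benzaldehyde | COCOc1c(OC)ccc(C=O)c1Br | intermediate
3 | 2-bromo-4-methoxy-3-(methoxymethoxy)phenyl formate | COCOc1c(OC)ccc(OC=O)c1Br | intermediate
4 | 2-bromo-4-methoxy-3-(methoxymethoxy)phenol | COCOc1c(OC)ccc(O)c1Br | intermediate
5 | 3-bromo-5-methoxy-4-(methoxymethoxy)cyclohexa-3,5-diene-1,2-dione | COCOC1=C(Br)C(=O)C(=O)C=C1OC | intermediate
6 | 3-bromo-5-methoxy-4-(methoxymethoxy)benzene-1,2-diol | COCOc1c(OC)cc(O)c(O)c1Br | intermediate
7 | 3-bromo-5-methoxy-4-(methoxymethoxy)-1,2-bis(trimethylsilyloxy)benzene | COCOc1c(OC)cc(O[Si](C)(C)C)c(O[Si](C)(C)C)c1Br | intermediate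
8 | 5-methoxy-4-(methoxymethoxy)-3-(trimethylsilyl)benzene-1,2-diol | COCOc1c(OC)cc(O)c(O)c1[Si](C)(C)C | intermediate
9 | 5-methoxy-4-(methoxymethoxy)-3-(trimethylsilyl)benzene-1,2-diyl bis(trifluoromethanesulfonate) | COCOc1c(OC)cc(OS(=O)(=O)C(F)(F)F)c(OS(=O)(=O)C(F)(F)F)c1[Si](C)(C)C | intermediate
10 | 3-methylbut-2-enal | CC(C)=CC=O | starting material
11 | 5-methoxy-4-(methoxymethoxy)-2,3-didehydrophenyl trifluoromethanesulfonate (aryne) | COCOC1=C(OC)C=C(OS(=O)(=O)C(F)(F)F)C#C1 | intermediate
12 | 5-methoxy-6-(methoxymethoxy)-2-(2-methylprop-1-enyl)-2H-1-benzoxet-3-yl trifluoromethanesulfonate (racemic, transient) | COCOc1c(OC)cc(OS(=O)(=O)C(F)(F)F)c2c1OC2C=C(C)C | intermediate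
13 | (6Z)-3-methoxy-2-(methoxymethoxy)-6-(3-methylbut-2-enylidene)-5-(triflyloxy)cyclohexa-2,4-dien-1-one | O=C1C(OCOC)=C(OC)C=C(OS(=O)(=O)C(F)(F)F)/C1=C/C=C(C)C | intermediate
14 | 7-methoxy-8-(methoxymethoxy)-2,2-dimethyl-2H-chromen-5-yl trifluoromethanesulfonate | COCOc1c(OC)cc(OS(=O)(=O)C(F)(F)F)c2C=CC(C)(C)Oc12 | intermediate
15 | 2-[7-methoxy-8-(methoxymethoxy)-2,2-dimethyl-2H-chromen-5-yl]-4,4,5,5-tetramethyl-1,3,2-dioxaborolane | COCOc1c(OC)cc(B3OC(C)(C)C(C)(C)O3)c2C=CC(C)(C)Oc12 | intermediate
16 | 1-(2,4-dihydroxyphenyl)ethanone | CC(=O)c1ccc(O)cc1O | starting material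
17 | 1-[2-hydroxy-4-(methoxymethoxy)phenyl]ethanone | CC(=O)c1ccc(OCOC)cc1O | intermediate
18 | (E)-3-(dimethylamino)-1-[2-hydroxy-4-(methoxymethoxy)phenyl]prop-2-en-1-one | CN(C)/C=C/C(=O)c1ccc(OCOC)cc1O | intermediate
19 | 3-iodo-7-(methoxymethoxy)-4H-chromen-4-one | COCOc1ccc2c(c1)occ(I)c2=O | intermediate
20 | 3-[7-methoxy-8-(methoxymethoxy)-2,2-dimethyl-2H-chromen-5-yl]-7-(methoxymethoxy)-4H-chromen-4-one | COCOc1ccc2c(c1)occ(-c1cc(OC)c(OCOC)c3OC(C)(C)C=Cc13)c2=O | intermediate
21 | 7-hydroxy-3-(8-hydroxy-7-methoxy-2,2-dimethyl-2H-chromen-5-yl)-4H-chromen-4-one | COc1cc(-c2coc3cc(O)ccc3c2=O)c2c(c1O)OC(C)(C)C=C2 | target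

Total step count: 12. Longest linear sequence: 9 (steps 1–7, 11, 12).

**Steps most likely to fail**

**Step 6.**
- What may go wrong: the carbonyl oxygen may attack C2' instead of C3' if the pull of the 4'-alkoxy group is not fully overridden by the C1' triflate. The aryne may also be lost to an ene reaction with the enal methyl groups, to fluoride, or to capture of the quinone methide by a second aryne. The enal may self-condense under the basic fluoride.
- Fallback: classical order, oxygen first and carbon second by a sigmatropic shift. It sets out from 19 and comes back at 20.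
- Commercial 5-bromo-2-hydroxy-3-methoxybenzaldehyde (COc1cc(Br)cc(C=O)c1O) is MOM-protected to 5-bromo-3-methoxy-2-(methoxymethoxy)benzaldehyde F1.
- Baeyer–Villiger oxidation gives 5-bromo-3-methoxy-2-(methoxymethoxy)phenyl formate F2, which is methanolysed to 5-bromo-3-methoxy-2-(methoxymethoxy)phenol F3.
- Miyaura borylation gives 3-methoxy-2-(methoxymethoxy)-5-(4,4,5,5-tetramethyl-1,3,2-dioxaborolan-2-yl)phenol F4.
- Suzuki–Miyaura coupling with 19 gives 3-[3-hydroxy-5-methoxy-4-(methoxymethoxy)phenyl]-7-(methoxymethoxy)-4H-chromen-4-one F5.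
- The free 3'-OH is alkylated with 3-chloro-3-methylbut-1-yne (DBU, cat. CuCl2, MeCN, 0 °C) to 3-[3-methoxy-4-(methoxymethoxy)-5-(2-methylbut-3-yn-2-yloxy)phenyl]-7-(methoxymethoxy)-4H-chromen-4-one F6.
- Heating F6 in o-xylene at 140 °C triggers an aromatic propargyl Claisen rearrangement, a 1,5-H shift and an oxa-6π closure at C2', the only free ortho carbon, to give 20.

**Step 4.**
- What may go wrong: butyllithium may attack silicon instead of bromine on the doubly silylated substrate, or the silyl migration may be incomplete. The very electron-rich catechol may oxidise in air, and protodesilylation may occur in the hydrolytic work-up.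
- Fallback: silicon goes in before the second oxygen, on a plain monophenol. It sets out from 4 and comes back at 8.
- Compound 4 is silylated with HMDS to [2-bromo-4-methoxy-3-(methoxymethoxy)phenoxy]trimethylsilane F7.
- Treatment with n-BuLi at −78 °C (retro-Brook) gives 4-methoxy-3-(methoxymethoxy)-2-(trimethylsilyl)phenol F8.
- Casnati–Skattebøl ortho-formylation (MgCl2, Et3N, paraformaldehyde) at the only free ortho carbon gives 2-hydroxy-5-methoxy-4-(methoxymethoxy)-3-(trimethylsilyl)benzaldehyde F9.
- Dakin oxidation (H2O2, aq NaOH) converts F9 into 8, which is triflated directly.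

**Step 3.**
- What may go wrong: over-oxidation may occur, or water or solvent may add to the electrophilic alkoxy-bromo-o-quinone before it is reduced. The MOM acetal on the quinone stage may also be lost.
- Fallback: the oxygen is brought in through a carbon substituent and no quinone is formed. It sets out from 4 and comes back at 6.
- Casnati–Skattebøl ortho-formylation of 4 gives 3-bromo-2-hydroxy-5-methoxy-4-(methoxymethoxy)benzaldehyde F10.
- Dakin oxidation (H2O2, aq NaOH) of F10 gives catechol 6.

**Further compounds**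
F1 | step 6 | 5-bromo-3-methoxy-2-(methoxymethoxy)benzaldehyde | COCOc1c(OC)cc(Br)cc1C=O
F2 | step 6 | 5-bromo-3-methoxy-2-(methoxymethoxy)phenyl formate | COCOc1c(OC)cc(Br)cc1OC=O
F3 | step 6 | 5-bromo-3-methoxy-2-(methoxymethoxy)phenol | COCOc1c(OC)cc(Br)cc1O
F4 | step 6 | 3-methoxy-2-(methoxymethoxy)-5-(4,4,5,5-tetramethyl-1,3,2-dioxaborolan-2-yl)phenol | COCOc1c(OC)cc(B2OC(C)(C)C(C)(C)O2)cc1O
F5 | step 6 | 3-[3-hydroxy-5-methoxy-4-(methoxymethoxy)phenyl]-7-(methoxymethoxy)-4H-chromen-4-one | COCOc1ccc2c(c1)occ(-c1cc(O)c(OCOC)c(OC)c1)c2=O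
F6 | step 6 | 3-[3-methoxy-4-(methoxymethoxy)-5-(2-methylbut-3-yn-2-yloxy)phenyl]-7-(methoxymethoxy)-4H-chromen-4-one | COCOc1ccc2c(c1)occ(-c1cc(OC(C)(C)C#C)c(OCOC)c(OC)c1)c2=O
F7 | step 4 | [2-bromo-4-methoxy-3-(methoxymethoxy)phenoxy]trimethylsilane | COCOc1c(OC)ccc(O[Si](C)(C)C)c1Br
F8 | step 4 | 4-methoxy-3-(methoxymethoxy)-2-(trimethylsilyl)phenol | COCOc1c(OC)ccc(O)c1[Si](C)(C)C
F9 | step 4 | 2-hydroxy-5-methoxy-4-(methoxymethoxy)-3-(trimethylsilyl)benzaldehyde | COCOc1c(OC)cc(C=O)c(O)c1[Si](C)(C)C
F10 | step 3 | 3-bromo-2-hydroxy-5-methoxy-4-(methoxymethoxy)benzaldehyde | COCOc1c(OC)cc(C=O)c(O)c1Br
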